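## Retrosynthetic overview
1. The dihydrofuran ring is disconnected at C8–C(spiro) and O7–CH(Ar). This traces back to a dehydrogenative [3+2] union of the C8–H/7-OH edge of a flavan-3-ol with the exocyclic C=C of an aurone (anodic key step, only H2 lost).
2. The aurone C=C comes from aldol condensation of 4,6-dihydroxybenzofuran-3(2H)-one 1 with 4-hydroxybenzaldehyde 2, via aldol 3, to give Z-aurone 4.
3. The flavan half is (+)-afzelechin 5, bought with the pyran ring and its 2R,3S centres in place.
4. Ring order: the benzofuranone ring (in 1) and the pyran ring (in 5) are bought. Only the dihydrofuran ring is built, C–C bond first (cation 6 to quinone methide 7) and C–O bond second, giving 8.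
5. Stereochemistry: the spiro/CH(Ar) relationship follows from the Z-alkene and a reversible ring closure. The absolute sense is induced by the centres of 5.

Assumption: 1, 2 and enantiopure plant-derived (+)-afzelechin 5 are catalogue compounds, 5 is the limiting reagent, and because the route has only two steps the risk list enters step 2 twice, once for each of its two independent risks.

## Route

Step 1
Reactants: 1 4,6-dihydroxybenzofuran-3(2H)-one; 2 4-hydroxybenzaldehyde
Product: 4 (Z)-4,6-dihydroxy-2-(4-hydroxybenzylidene)benzofuran-3(2H)-one (4,6,4'-trihydroxyaurone), via aldol adduct 3 (not isolated)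
Conditions: KOH (50% aq), MeOH, reflux, 3 h; then 2 M HCl to pH 2, filter
Reagents that add atoms: none
Why: Claisen–Schmidt-type aldol condensation at the acidic C2–H2 of the coumaranone followed by E1cB loss of water, a standard entry to free polyhydroxyaurones that gives only the thermodynamically favoured Z-alkene (aryl syn to the ring O), with no stereocentre surviving.

Step 2
Reactants: 4 (Z)-4,6,4'-trihydroxyaurone; 5 (+)-afzelechin, (2R,3S)-2-(4-hydroxyphenyl)chroman-3,5,7-triol
Product: 8 (2S,2'R,3'S,8'S)-3',4,5',6-tetrahydroxy-2',8'-bis(4-hydroxyphenyl)-3',4'-dihydro-2'H,3H,8'H-spiro[benzofuran-2,9'-furo[2,3-h]chromen]-3-one (target CNP0228515.1), via quinone-methide oxocarbenium cation 6 (not isolated), via C8-linked p-quinone methide 7 (not isolated)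
Conditions: BDD anode, Pt cathode, undivided cell, 2 mA cm−2, 2.1 F mol−1 (on 4); 2,6-lutidine (2 equiv), n-Bu4NPF6 (0.05 M), HFIP–MeCN 4:1, 5 °C, Ar, dark; 4 (1.3 equiv) added over 4 h; RP-18 chromatography
Reagents that add atoms: none
Why: Proposed new method: an anodic dehydrogenative formal [3+2] annulation in which the aurone, not the phenol partner, is the oxidised component; in lutidine/HFIP only the vinylogous acid 4 (pKa about 7, against about 9.4 for 5 and 9.3 for the solvent) is ionised, its push–pull 4'-phenolate form is the most easily oxidised species present and loses 2 e− to give the HFIP-stabilised cation 6, whose charge sits at C2 (vinylogous para position, the only site with α-oxygen stabilisation); C8 of 5, the most nucleophilic carbon in the flask (C8 over C6 as usual for flavan-3-ols), attacks C2 in an SEAr step that makes the quaternary C–C bond, loss of H+ gives quinone methide 7, and the neighbouring 7-OH closes the dihydrofuran by 5-exo-trig oxa-1,6-addition while the two released protons are reduced to H2 at the cathode, so the buffered medium never turns acidic enough to aromatise the product to the 3-aroylbenzofuran isomer; the aryl group ends cis to the benzofuranone ring O and anti to C3=O, which is the relationship already present in the Z-alkene and also the thermodynamic result of the reversible closure; the absolute sense comes from the bought 2R,3S centres, because C8 is attacked on the flavan face opposite the 2-aryl group with the flat quinone-methide arm stacked over ring A and the benzo ring turned away from the pyran, a model that leads to 2S,8'S; only a modest d.r. of about 2:1 is assumed, and the 2R,8'R isomer and any C6 regioisomer are removed on RP-18; the closest known reaction types are the anodic or photocatalytic oxidative [3+2] cycloaddition of phenols with styrenes, the oxidative β-5 coupling of 4-hydroxystyrenes to dihydrobenzofuran neolignans, and anodic phenol–arene cross-coupling in HFIP, none of which has been shown for an aurone, for bond formation at a fully substituted alkene carbon giving a spiro centre, or for an unprotected flavan-3-ol.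

## Compound list
1 | 4,6-dihydroxybenzofuran-3(2H)-one | O=C1COc2cc(O)cc(O)c12 | starting material
2 | 4-hydroxybenzaldehyde | O=Cc1ccc(O)cc1 | starting material
3 | 4,6-dihydroxy-2-[hydroxy(4-hydroxyphenyl)methyl]benzofuran-3(2H)-one (aldol adduct, not isolated, stereoisomer mixture, both centres lost on dehydration) | O=C1C(C(O)c2ccc(O)cc2)Oc2cc(O)cc(O)c12 | intermediate
4 | (Z)-4,6-dihydroxy-2-(4-hydroxybenzylidene)benzofuran-3(2H)-one | O=C1/C(=C/c2ccc(O)cc2)Oc2cc(O)cc(O)c12 | intermediate
5 | (+)-afzelechin, (2R,3S)-2-(4-hydroxyphenyl)chroman-3,5,7-triol | O[C@H]1Cc2c(O)cc(O)cc2O[C@@H]1c1ccc(O)cc1 | starting material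
6 | 4,6-dihydroxy-3-oxo-2-[(4-oxocyclohexa-2,5-dien-1-ylidene)methyl]-2,3-dihydrobenzofuran-2-ylium (two-electron-oxidised aurone, not isolated) | O=C1C=CC(=C[C+]2Oc3cc(O)cc(O)c3C2=O)C=C1 | intermediate
7 | (2R)-4,6-dihydroxy-2-[(4-oxocyclohexa-2,5-dien-1-ylidene)methyl]-2-[(2R,3S)-3,5,7-trihydroxy-2-(4-hydroxyphenyl)chroman-8-yl]benzofuran-3(2H)-one (not isolated; same spatial arrangement at C2 as in 8, the descriptor differs only through CIP ranking) | O=C1c2c(O)cc(O)cc2O[C@]1(C=C1C=CC(=O)C=C1)c1c(O)cc(O)c2c1O[C@H](c1ccc(O)cc1)[C@@H](O)C2 | intermediate
8 | (2S,2'R,3'S,8'S)-3',4,5',6-tetrahydroxy-2',8'-bis(4-hydroxyphenyl)-3',4'-dihydro-2'H,3H,8'H-spiro[benzofuran-2,9'-furo[2,3-h]chromen]-3-one (spiro C is S, dihydrofuran CH(Ar) is S with the aryl cis to the benzofuranone ring O, flavan part is 2R,3S) | O=C1c2c(O)cc(O)cc2O[C@]12c1c(cc(O)c3c1O[C@H](c1ccc(O)cc1)[C@@H](O)C3)O[C@H]2c1ccc(O)cc1 | target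

## Totals
Total step count: 2. Longest linear sequence: 2.

## Steps most likely to fail

1. **Step 2, bond formation (the proposed new method).**
   - Risks are oxidation of 5 instead of 4, aurone oligomers, anode fouling, or no bond at the hindered C2.
   - The fallback sets out from 4 and 5 and comes back at quinone methide 7, and so at 8.
   - It gives up electrosynthesis and the selective two-electron oxidation of one partner, and uses the classical radical–radical phenol coupling instead.
   - Compounds 4 and 5 (2 equiv, excess recovered) are stirred with Ag2O (1.1 equiv) in acetone–toluene at 50 °C in the dark.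
   - Both phenols become phenoxyl radicals, which combine in the β-5 mode (C2 of the aurone radical with C8 of the flavanyl radical), tautomerise to 7 and close to 8.
   - This is the known oxidative coupling that gives dihydrobenzofuran neolignans from isoeugenol or coniferyl alcohol, viniferins from resveratrol, and flavonolignans from unprotected taxifolin.
   - No new compound is made (F0).

2. **Step 2, facial and C8/C6 selectivity and isolation of the free polyphenol.**
   - The inducing centres are remote from the new ones, so the d.r. may approach 1:1 and the free isomers may co-elute.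
   - The fallback sets out from crude 8 (the mixture with its 2R,8'R isomer) and comes back at pure 8.
   - The crude product is acetylated (Ac2O, pyridine, cat. DMAP, 0 °C to rt) to the hexa-O-acetate of 8 F1.
   - F1 is separated from its diastereomer and from regioisomers by silica chromatography and crystallisation.
   - It is then deacetylated with cat. K2CO3 in MeOH at 0 °C under Ar and quenched into pH 5 buffer. The short, cold treatment avoids opening of the spiro ring.

3. **Step 1.**
   - The polyphenolates of 1 and 2 are poor aldol partners, and 1 can autoxidise in hot alkali.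
   - The fallback sets out from 1 and 2 and comes back at 4.
   - The two are heated in acetic anhydride (120 °C). The phenols are acetylated in situ, so a neutral ketone condenses with a neutral, more electrophilic aldehyde.
   - This gives (Z)-4,6-diacetoxy-2-(4-acetoxybenzylidene)benzofuran-3(2H)-one F2, which crystallises.
   - Methanolysis with cat. HCl in MeOH at reflux then liberates 4.

## Further compounds
F0 | step 2 | none | none
F1 | step 2 | hexa-O-acetate of 8 (2S,2'R,3'S,8'S) | O=C1c2c(OC(C)=O)cc(OC(C)=O)cc2O[C@]12c1c(cc(OC(C)=O)c3c1O[C@H](c1ccc(OC(C)=O)cc1)[C@@H](OC(C)=O)C3)O[C@H]2c1ccc(OC(C)=O)cc1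
F2 | step 1 | (Z)-4,6-diacetoxy-2-(4-acetoxybenzylidene)benzofuran-3(2H)-one | O=C1/C(=C/c2ccc(OC(C)=O)cc2)Oc2cc(OC(C)=O)cc(OC(C)=O)c12
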